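**Retrosynthetic overview**
- The target is cut at C1–C14, the one bond shared by the 14-membered carbocycle (C1–C14) and the cis-fused α-methylene-γ-butyrolactone (O–C14–C1–C15–C16).
- The key step is an indium Barbier macrocyclisation of an acyclic (Z)-2-(bromomethyl)enoate carrying a free α-hydroxy aldehyde. It closes the carbocycle, then the lactone (O14–C16), and sets C1 and C14 from the free C13–OH.
- The seco chain: C7–C14 from (S)-citronellal (C12 from the pool, C13 by proline aminoxylation, C8 by Sharpless epoxidation and hydride opening); C1–C5 by an E-selective Wittig reaction; union at C5–C6 by copper acetylide allylation, then Lindlar reduction to the 6Z alkene; C15–C17 from methyl propiolate.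
- Ring order: carbocycle and γ-lactone together in the key step, then the C3–C4 oxirane last by reagent-controlled epoxidation.

Key step: step 19

Remark: atom labels follow cembrane numbering of the target (C1 = ring CH bearing C15; C3/C4 = oxirane; C6=C7; C8 = C(Me)OH; C12 = CHMe; C13 = CHOH; C14 = CH–O; C16 = lactone C=O; C17 = exocyclic CH2). The Baylis–Hillman-type adduct and its mesylate are carried as C1-epimer mixtures, since C1 becomes sp2 in the next compound. The ring closure is assumed to keep the chelation/syn preference known for the intermolecular reaction.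

**Route**

Step 1
Reactants: 1 (S)-citronellal
Product: 4 (2R,3S)-3,7-dimethyloct-6-ene-1,2-diol, via anilinooxy aldehyde 2 (not isolated), via anilinooxy alcohol 3 (not isolated)
Conditions: PhNO, L-proline (20 mol %), CHCl3, 4 °C; NaBH4, EtOH, 0 °C; then Zn, AcOH, rt
Reagents that add atoms: nitrosobenzene O=Nc1ccccc1
Why: Proline-catalysed α-aminoxylation (O-selective nitroso aldol of the enamine) should set C13 as R under catalyst control, syn to the pool-derived C12 methyl, and in-flask borohydride reduction and reductive N–O cleavage give the diol.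

Step 2
Reactants: 4 (2R,3S)-3,7-dimethyloct-6-ene-1,2-diol
Product: 5 (4R)-2,2-dimethyl-4-[(2S)-6-methylhept-5-en-2-yl]-1,3-dioxolane
Conditions: Me2C(OMe)2, PPTS (cat.), CH2Cl2, rt
Reagents that add atoms: 2,2-dimethoxypropane COC(C)(C)OC
Why: Acid-catalysed transketalisation closes the five-membered acetonide of the terminal 1,2-diol and touches no stereocentre.

Step 3
Reactants: 5 (4R)-2,2-dimethyl-4-[(2S)-6-methylhept-5-en-2-yl]-1,3-dioxolane
Product: 6 (2E,6S)-6-[(4R)-2,2-dimethyl-1,3-dioxolan-4-yl]-2-methylhept-2-en-1-ol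
Conditions: SeO2 (cat.), t-BuOOH, salicylic acid (cat.), CH2Cl2, rt
Reagents that add atoms: selenium dioxide O=[Se]=O; tert-butyl hydroperoxide CC(C)(C)OO
Why: Riley allylic oxidation (ene reaction, then [2,3]-shift) should hydroxylate the (E)-methyl group of the trisubstituted alkene selectively and keep the E geometry.

Step 4
Reactants: 6 (2E,6S)-6-[(4R)-2,2-dimethyl-1,3-dioxolan-4-yl]-2-methylhept-2-en-1-ol
Product: 7 [(2R,3R)-3-{(3S)-3-[(4R)-2,2-dimethyl-1,3-dioxolan-4-yl]butyl}-2-methyloxiran-2-yl]methanol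
Conditions: Ti(Oi-Pr)4 (10 mol %), D-(−)-diethyl tartrate (12 mol %), t-BuOOH, 4 Å MS, CH2Cl2, −20 °C
Reagents that add atoms: tert-butyl hydroperoxide CC(C)(C)OO
Why: Sharpless asymmetric epoxidation of an (E)-2-methylallylic alcohol, in which D-(−)-tartrate should give the (2R,3R)-epoxide and so fix the C8–O bond of the later tertiary alcohol.

Step 5
Reactants: 7 [(2R,3R)-3-{(3S)-3-[(4R)-2,2-dimethyl-1,3-dioxolan-4-yl]butyl}-2-methyloxiran-2-yl]methanol
Product: 8 (2S,6S)-6-[(4R)-2,2-dimethyl-1,3-dioxolan-4-yl]-2-methylheptane-1,2-diol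
Conditions: LiAlH4, THF, 0 °C to rt
Reagents that add atoms: none
Why: Hydride should open the epoxide by SN2 attack at the secondary carbon C9 (the quaternary C8 cannot be attacked), so the C8–O bond is kept and C8 becomes the (S)-tertiary alcohol.

Step 6
Reactants: 8 (2S,6S)-6-[(4R)-2,2-dimethyl-1,3-dioxolan-4-yl]-2-methylheptane-1,2-diol
Product: 9 (2S,6S)-6-[(4R)-2,2-dimethyl-1,3-dioxolan-4-yl]-2-hydroxy-2-methylheptanal
Conditions: SO3·pyridine, i-Pr2NEt, DMSO/CH2Cl2, 0 °C; crude product used directly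
Reagents that add atoms: none
Why: Parikh–Doering oxidation converts only the primary alcohol (the tertiary one cannot be oxidised), and the quaternary α-carbon cannot epimerise.

Step 7
Reactants: 9 (2S,6S)-6-[(4R)-2,2-dimethyl-1,3-dioxolan-4-yl]-2-hydroxy-2-methylheptanal
Product: 10 (3S,7S)-7-[(4R)-2,2-dimethyl-1,3-dioxolan-4-yl]-3-methyloct-1-yn-3-ol
Conditions: dimethyl (1-diazo-2-oxopropyl)phosphonate, K2CO3, MeOH, 0 °C to rt
Reagents that add atoms: dimethyl (1-diazo-2-oxopropyl)phosphonate CC(=O)C(=[N+]=[N-])P(=O)(OC)OC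
Why: Seyferth–Gilbert homologation in its Ohira–Bestmann form adds C6 and gives the terminal alkyne under mild carbonate conditions that leave the tertiary carbinol untouched.

Step 8
Reactants: 11 3-[(tert-butyldimethylsilyl)oxy]propanal; 12 ethyl 2-(triphenylphosphoranylidene)propanoate
Product: 13 ethyl (2E)-5-[(tert-butyldimethylsilyl)oxy]-2-methylpent-2-enoate
Conditions: CH2Cl2, rt
Reagents that add atoms: none
Why: Wittig olefination with an α-branched stabilised ylide should give the E-trisubstituted enoate (the future C3=C4) with high selectivity.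

Step 9
Reactants: 13 ethyl (2E)-5-[(tert-butyldimethylsilyl)oxy]-2-methylpent-2-enoate
Product: 14 (2E)-5-[(tert-butyldimethylsilyl)oxy]-2-methylpent-2-en-1-ol
Conditions: i-Bu2AlH (2.2 equiv), CH2Cl2, −78 °C
Reagents that add atoms: none
Why: 1,2-Reduction of the enoate by DIBAL-H gives the allylic alcohol without touching the alkene geometry or the silyl ether.

Step 10
Reactants: 14 (2E)-5-[(tert-butyldimethylsilyl)oxy]-2-methylpent-2-en-1-ol
Product: 15 {[(3E)-5-bromo-4-methylpent-3-en-1-yl]oxy}(tert-butyl)dimethylsilane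
Conditions: CBr4, PPh3, CH2Cl2, 0 °C
Reagents that add atoms: carbon tetrabromide BrC(Br)(Br)Br
Why: Appel bromination proceeds by SN2 at the primary allylic carbon, so no allylic transposition or E/Z change is expected.

Step 11
Reactants: 10 (3S,7S)-7-[(4R)-2,2-dimethyl-1,3-dioxolan-4-yl]-3-methyloct-1-yn-3-ol; 15 {[(3E)-5-bromo-4-methylpent-3-en-1-yl]oxy}(tert-butyl)dimethylsilane
Product: 16 (2S,6S,10E)-13-[(tert-butyldimethylsilyl)oxy]-2-[(4R)-2,2-dimethyl-1,3-dioxolan-4-yl]-6,10-dimethyltridec-10-en-7-yn-6-ol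
Conditions: CuI (20 mol %), K2CO3, DMF, rt
Reagents that add atoms: none
Why: Copper acetylide alkylation of a primary allylic bromide forms C5–C6 in the SN2 sense and gives the skipped enyne; the free tertiary hydroxyl is tolerated.

Step 12
Reactants: 16 (2S,6S,10E)-13-[(tert-butyldimethylsilyl)oxy]-2-[(4R)-2,2-dimethyl-1,3-dioxolan-4-yl]-6,10-dimethyltridec-10-en-7-yn-6-ol
Product: 17 (2S,6S,7Z,10E)-13-[(tert-butyldimethylsilyl)oxy]-2-[(4R)-2,2-dimethyl-1,3-dioxolan-4-yl]-6,10-dimethyltrideca-7,10-dien-6-ol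
Conditions: H2 (1 atm), Lindlar catalyst, quinoline, EtOAc, rt
Reagents that add atoms: none
Why: Syn semi-hydrogenation on poisoned palladium should give the Z-C6=C7 alkene and leave the trisubstituted alkene untouched.

Step 13
Reactants: 17 (2S,6S,7Z,10E)-13-[(tert-butyldimethylsilyl)oxy]-2-[(4R)-2,2-dimethyl-1,3-dioxolan-4-yl]-6,10-dimethyltrideca-7,10-dien-6-ol
Product: 18 (3E,6Z,8S,12S)-12-[(4R)-2,2-dimethyl-1,3-dioxolan-4-yl]-4,8-dimethyltrideca-3,6-diene-1,8-diol
Conditions: TBAF, THF, 0 °C to rt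
Reagents that add atoms: none
Why: Fluoride-induced desilylation frees the primary C1 alcohol and does not affect the acetonide.

Step 14
Reactants: 18 (3E,6Z,8S,12S)-12-[(4R)-2,2-dimethyl-1,3-dioxolan-4-yl]-4,8-dimethyltrideca-3,6-diene-1,8-diol
Product: 19 (3E,6Z,8S,12S)-12-[(4R)-2,2-dimethyl-1,3-dioxolan-4-yl]-8-hydroxy-4,8-dimethyltrideca-3,6-dienal
Conditions: Dess–Martin periodinane, NaHCO3, CH2Cl2, 0 °C; crude product used at once
Reagents that add atoms: none
Why: Buffered Dess–Martin oxidation is the mild, non-basic way to a β,γ-unsaturated aldehyde without migration of the C3=C4 bond, and the tertiary alcohol is inert.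

Step 15
Reactants: 19 (3E,6Z,8S,12S)-12-[(4R)-2,2-dimethyl-1,3-dioxolan-4-yl]-8-hydroxy-4,8-dimethyltrideca-3,6-dienal; 20 methyl propiolate
Product: 21 methyl (3RS,5E,8Z,10S,14S)-14-[(4R)-2,2-dimethyl-1,3-dioxolan-4-yl]-3,10-dihydroxy-6,10-dimethyl-2-methylidenepentadeca-5,8-dienoate
Conditions: i-Bu2AlH, NMO, THF, 0 °C, then 20; then 19, 0 °C to rt
Reagents that add atoms: none
Why: Hydroalumination of the propiolate gives an α-(methoxycarbonyl)vinylalane that adds 1,2 to the aldehyde (vinylalumination, an amine-free route to Baylis–Hillman-type adducts) and so installs C15–C17.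

Step 16
Reactants: 21 methyl (3RS,5E,8Z,10S,14S)-14-[(4R)-2,2-dimethyl-1,3-dioxolan-4-yl]-3,10-dihydroxy-6,10-dimethyl-2-methylidenepentadeca-5,8-dienoate
Product: 23 methyl (2Z,5E,8Z,10S,14S)-2-(bromomethyl)-14-[(4R)-2,2-dimethyl-1,3-dioxolan-4-yl]-10-hydroxy-6,10-dimethylpentadeca-2,5,8-trienoate, via allylic mesylate 22 (not isolated)
Conditions: Ms2O, Et3N, CH2Cl2, −20 °C; then LiBr, THF, 0 °C to rt
Reagents that add atoms: methanesulfonic anhydride CS(=O)(=O)OS(C)(=O)=O; lithium bromide [Li+].[Br-]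
Why: Sulfonylation of the secondary allylic alcohol followed by SN2′ displacement with bromide should give the thermodynamically preferred primary (Z)-allylic bromide, while the hindered tertiary alcohol is not sulfonylated.

Step 17
Reactants: 23 methyl (2Z,5E,8Z,10S,14S)-2-(bromomethyl)-14-[(4R)-2,2-dimethyl-1,3-dioxolan-4-yl]-10-hydroxy-6,10-dimethylpentadeca-2,5,8-trienoate
Product: 24 methyl (2Z,5E,8Z,10S,14S,15R)-2-(bromomethyl)-10,15,16-trihydroxy-6,10,14-trimethylhexadeca-2,5,8-trienoate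
Conditions: AcOH/THF/H2O (3:1:1), rt
Reagents that add atoms: none
Why: Mild aqueous acetic acid hydrolyses the terminal acetonide and is too weak to ionise the tertiary allylic alcohol or the ester-deactivated allylic bromide.

Step 18
Reactants: 24 methyl (2Z,5E,8Z,10S,14S,15R)-2-(bromomethyl)-10,15,16-trihydroxy-6,10,14-trimethylhexadeca-2,5,8-trienoate
Product: 25 methyl (2Z,5E,8Z,10S,14S,15R)-2-(bromomethyl)-10,15-dihydroxy-6,10,14-trimethyl-16-oxohexadeca-2,5,8-trienoate
Conditions: TEMPO (10 mol %), PhI(OAc)2, CH2Cl2, 0 °C to rt; crude product used directly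
Reagents that add atoms: none
Why: The oxoammonium oxidation is selective for the primary hydroxyl over the secondary and tertiary ones and gives the free α-hydroxy aldehyde without epimerising C13.

Step 19
Reactants: 25 methyl (2Z,5E,8Z,10S,14S,15R)-2-(bromomethyl)-10,15-dihydroxy-6,10,14-trimethyl-16-oxohexadeca-2,5,8-trienoate
Product: 28 (3aS,5E,8Z,10S,14S,15R,15aR)-10,15-dihydroxy-6,10,14-trimethyl-3-methylidene-3a,4,7,10,11,12,13,14,15,15a-decahydrocyclotetradeca[b]furan-2(3H)-one, via allylindium bromide 26 (not isolated), via hydroxy ester 27 (not isolated)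
Conditions: In powder (4 equiv), THF/H2O (1:1), rt, slow addition of 25 to 2 mM; then aq. HCl to pH 3, rt
Reagents that add atoms: indium [In]
Why: Indium inserts into the allylic C17–Br bond to give the γ-substituted 2-(methoxycarbonyl)allylindium 26, which adds through C1 (SE2′) to the C14 aldehyde, and the resulting γ-hydroxy ester 27 lactonises. The closest known reaction is the indium- or zinc-mediated Barbier synthesis of cis-β,γ-disubstituted α-methylene-γ-butyrolactones from 2-(bromomethyl)alk-2-enoates and aldehydes, together with its metal-mediated intramolecular versions that close carbocycles onto aldehydes. The carbocycle closes in a 14-exo-trig mode on the aldehyde carbonyl (C1–C14), and the lactone closes by 5-exo-trig acyl substitution of O14 on C16. C14 should be set by the indium chelate between the free C13–OH and the aldehyde oxygen (attack anti to the C12 branch, 13,14-syn), and C1 by the syn preference of this ester-bearing allylindium in its cyclic transition state, which places H1 and H14 cis as the cis-fused lactone requires. The step needs γ- over α-attack of the allyl unit (α-attack would need a 16-membered ring and give the less stable non-conjugated adduct) and ring closure over oligomerisation (slow addition at high dilution in a water-rich medium that tolerates the free hydroxyls). It also needs γ- over δ-lactone formation, which the five-membered ring through O14 should win over the six-membered ring through O13.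

Step 20
Reactants: 28 (3aS,5E,8Z,10S,14S,15R,15aR)-10,15-dihydroxy-6,10,14-trimethyl-3-methylidene-3a,4,7,10,11,12,13,14,15,15a-decahydrocyclotetradeca[b]furan-2(3H)-one
Product: 29 CNP0304380.1, (1S,3R,4R,6Z,8S,12S,13R,14R)-3,4-epoxy-8,13-dihydroxycembra-6,15(17)-dien-16,14-olide
Conditions: D-fructose-derived Shi ketone (30 mol %), Oxone, K2CO3, n-Bu4NHSO4, MeCN/DMM/aq. borate buffer, 0 °C
Reagents that add atoms: potassium peroxymonosulfate (Oxone) [K+].[O-]S(=O)(=O)OO
Why: Shi epoxidation by the chiral dioxirane should pick the only electron-rich trisubstituted E-alkene (C3=C4) and give the (3R,4R)-oxirane under reagent control, while the cis-disubstituted allylic alkene and the electron-poor methylene lactone should not react.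

**Compound list**

1 | (3S)-3,7-dimethyloct-6-enal, (S)-citronellal | O=CC[C@@H](C)CCC=C(C)C | starting material
2 | (2R,3S)-3,7-dimethyl-2-(phenylaminooxy)oct-6-enal | O=C[C@H](ONc1ccccc1)[C@@H](C)CCC=C(C)C | intermediate
3 | (2R,3S)-3,7-dimethyl-2-(phenylaminooxy)oct-6-en-1-ol | OC[C@H](ONc1ccccc1)[C@@H](C)CCC=C(C)C | intermediate
4 | (2R,3S)-3,7-dimethyloct-6-ene-1,2-diol | OC[C@H](O)[C@@H](C)CCC=C(C)C | intermediate
5 | (4R)-2,2-dimethyl-4-[(2S)-6-methylhept-5-en-2-yl]-1,3-dioxolane | CC(C)=CCC[C@H](C)[C@@H]1COC(C)(C)O1 | intermediate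
6 | (2E,6S)-6-[(4R)-2,2-dimethyl-1,3-dioxolan-4-yl]-2-methylhept-2-en-1-ol | OC/C(C)=C/CC[C@H](C)[C@@H]1COC(C)(C)O1 | intermediate
7 | [(2R,3R)-3-{(3S)-3-[(4R)-2,2-dimethyl-1,3-dioxolan-4-yl]butyl}-2-methyloxiran-2-yl]methanol | OC[C@@]1(C)O[C@@H]1CC[C@H](C)[C@@H]2COC(C)(C)O2 | intermediate
8 | (2S,6S)-6-[(4R)-2,2-dimethyl-1,3-dioxolan-4-yl]-2-methylheptane-1,2-diol | OC[C@@](C)(O)CCC[C@H](C)[C@@H]1COC(C)(C)O1 | intermediate
9 | (2S,6S)-6-[(4R)-2,2-dimethyl-1,3-dioxolan-4-yl]-2-hydroxy-2-methylheptanal | O=C[C@@](C)(O)CCC[C@H](C)[C@@H]1COC(C)(C)O1 | intermediate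
10 | (3S,7S)-7-[(4R)-2,2-dimethyl-1,3-dioxolan-4-yl]-3-methyloct-1-yn-3-ol | C#C[C@@](C)(O)CCC[C@H](C)[C@@H]1COC(C)(C)O1 | intermediate
11 | 3-[(tert-butyldimethylsilyl)oxy]propanal | O=CCCO[Si](C)(C)C(C)(C)C | starting material
12 | ethyl 2-(triphenylphosphoranylidene)propanoate | CCOC(=O)C(C)=P(c1ccccc1)(c1ccccc1)c1ccccc1 | starting material
13 | ethyl (2E)-5-[(tert-butyldimethylsilyl)oxy]-2-methylpent-2-enoate | CCOC(=O)/C(C)=C/CCO[Si](C)(C)C(C)(C)C | intermediate
14 | (2E)-5-[(tert-butyldimethylsilyl)oxy]-2-methylpent-2-en-1-ol | OC/C(C)=C/CCO[Si](C)(C)C(C)(C)C | intermediate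
15 | {[(3E)-5-bromo-4-methylpent-3-en-1-yl]oxy}(tert-butyl)dimethylsilane | BrC/C(C)=C/CCO[Si](C)(C)C(C)(C)C | intermediate
16 | (2S,6S,10E)-13-[(tert-butyldimethylsilyl)oxy]-2-[(4R)-2,2-dimethyl-1,3-dioxolan-4-yl]-6,10-dimethyltridec-10-en-7-yn-6-ol | CC(C)(C)[Si](C)(C)OCC/C=C(C)/CC#C[C@@](C)(O)CCC[C@H](C)[C@@H]1COC(C)(C)O1 | intermediate
17 | (2S,6S,7Z,10E)-13-[(tert-butyldimethylsilyl)oxy]-2-[(4R)-2,2-dimethyl-1,3-dioxolan-4-yl]-6,10-dimethyltrideca-7,10-dien-6-ol | CC(C)(C)[Si](C)(C)OCC/C=C(C)/C/C=C\[C@@](C)(O)CCC[C@H](C)[C@@H]1COC(C)(C)O1 | intermediate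
18 | (3E,6Z,8S,12S)-12-[(4R)-2,2-dimethyl-1,3-dioxolan-4-yl]-4,8-dimethyltrideca-3,6-diene-1,8-diol | OCC/C=C(C)/C/C=C\[C@@](C)(O)CCC[C@H](C)[C@@H]1COC(C)(C)O1 | intermediate
19 | (3E,6Z,8S,12S)-12-[(4R)-2,2-dimethyl-1,3-dioxolan-4-yl]-8-hydroxy-4,8-dimethyltrideca-3,6-dienal | O=CC/C=C(C)/C/C=C\[C@@](C)(O)CCC[C@H](C)[C@@H]1COC(C)(C)O1 | intermediate
20 | methyl prop-2-ynoate (methyl propiolate) | C#CC(=O)OC | starting material
21 | methyl (3RS,5E,8Z,10S,14S)-14-[(4R)-2,2-dimethyl-1,3-dioxolan-4-yl]-3,10-dihydroxy-6,10-dimethyl-2-methylidenepentadeca-5,8-dienoate | C=C(C(=O)OC)C(O)C/C=C(C)/C/C=C\[C@@](C)(O)CCC[C@H](C)[C@@H]1COC(C)(C)O1 | intermediate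
22 | methyl (3RS,5E,8Z,10S,14S)-14-[(4R)-2,2-dimethyl-1,3-dioxolan-4-yl]-10-hydroxy-3-(methanesulfonyloxy)-6,10-dimethyl-2-methylidenepentadeca-5,8-dienoate | C=C(C(=O)OC)C(OS(C)(=O)=O)C/C=C(C)/C/C=C\[C@@](C)(O)CCC[C@H](C)[C@@H]1COC(C)(C)O1 | intermediate
23 | methyl (2Z,5E,8Z,10S,14S)-2-(bromomethyl)-14-[(4R)-2,2-dimethyl-1,3-dioxolan-4-yl]-10-hydroxy-6,10-dimethylpentadeca-2,5,8-trienoate | BrC/C(C(=O)OC)=C\C/C=C(C)/C/C=C\[C@@](C)(O)CCC[C@H](C)[C@@H]1COC(C)(C)O1 | intermediate
24 | methyl (2Z,5E,8Z,10S,14S,15R)-2-(bromomethyl)-10,15,16-trihydroxy-6,10,14-trimethylhexadeca-2,5,8-trienoate | BrC/C(C(=O)OC)=C\C/C=C(C)/C/C=C\[C@@](C)(O)CCC[C@H](C)[C@@H](O)CO | intermediate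
25 | methyl (2Z,5E,8Z,10S,14S,15R)-2-(bromomethyl)-10,15-dihydroxy-6,10,14-trimethyl-16-oxohexadeca-2,5,8-trienoate | BrC/C(C(=O)OC)=C\C/C=C(C)/C/C=C\[C@@](C)(O)CCC[C@H](C)[C@@H](O)C=O | intermediate
26 | C17 σ-allylindium dibromide of 25 (drawn as the monomeric indium(III) species) | Br[In](Br)C/C(C(=O)OC)=C\C/C=C(C)/C/C=C\[C@@](C)(O)CCC[C@H](C)[C@@H](O)C=O | intermediate
27 | methyl 2-[(1S,2R,3R,4S,8S,9Z,12E)-2,3,8-trihydroxy-4,8,12-trimethylcyclotetradeca-9,12-dien-1-yl]prop-2-enoate | C=C(C(=O)OC)[C@@H]1C/C=C(C)/C/C=C\[C@@](C)(O)CCC[C@H](C)[C@@H](O)[C@@H]1O | intermediate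
28 | (3aS,5E,8Z,10S,14S,15R,15aR)-10,15-dihydroxy-6,10,14-trimethyl-3-methylidene-3a,4,7,10,11,12,13,14,15,15a-decahydrocyclotetradeca[b]furan-2(3H)-one | C=C1C(=O)O[C@H]2[C@H](O)[C@@H](C)CCC[C@](C)(O)/C=C\C/C(C)=C/C[C@@H]12 | intermediate
29 | CNP0304380.1, (1S,3R,4R,6Z,8S,12S,13R,14R)-3,4-epoxy-8,13-dihydroxycembra-6,15(17)-dien-16,14-olide | C=C1C(=O)O[C@H]2[C@H](O)[C@@H](C)CCC[C@](C)(O)/C=C\C[C@@]3(C)O[C@@H]3C[C@@H]12 | target

**Step count and risks**

Total step count: 20. Longest linear sequence: 17 (steps 1–7 and 11–20).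

Steps most likely to fail:

1. Step 19 (key step). The allylindium may add between molecules (oligomers) or be protonated before it finds the aldehyde, and the tether may override the chelate-controlled facial choice, giving the 13,14-anti or the trans-lactone series. Fallback: the C1–C14 bond and the lactone are made between two molecules, where the syn,syn outcome has intermolecular precedent, and the ring is closed at C6=C7 by metathesis. It sets out from 10 and 15 and returns at 28.
   - From 10, Lindlar semi-hydrogenation should give the vinyl carbinol F1, aqueous acetic acid the triol F2, and TEMPO/PhI(OAc)2 the α-hydroxy aldehyde F3.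
   - From 15, CuI-catalysed coupling with vinylmagnesium bromide should give the skipped diene silyl ether F4, TBAF the dienol F5, Dess–Martin oxidation the dienal F6, vinylalumination with 20 the Baylis–Hillman-type adduct F7, and NBS/Me2S the allylic bromide F8.
   - Indium-mediated Barbier coupling of F3 with F8 in THF/H2O should give the open-chain hydroxy ester F9, which lactonises to the acyclic cis-lactone F10.
   - Z-selective ring-closing metathesis of F10 (cyclometalated ruthenium catalyst, high dilution) should close the 14-membered ring and give 28.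

2. Step 20. The macrocycle may expose only one face of C3=C4 and so override the catalyst, delivering oxygen to the wrong face, and the basic medium may attack the methylene lactone. Fallback: oxygen is brought to the opposite face by anti-addition and ring closure instead of direct transfer. It sets out from 28 and returns at 29.
   - TESOTf/2,6-lutidine should give the bis(triethylsilyl) ether F11, which blocks bromo-etherification by O8.
   - NBS in THF/H2O should give the bromohydrin F12 (Br at C3, OH at C4, anti).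
   - DBU should close the silylated oxirane F13 with inversion at C3.
   - Acetic-acid-buffered TBAF should then give 29.

3. Step 15. The C3=C4 bond of the β,γ-unsaturated aldehyde may migrate into conjugation, or the aldehyde may enolise or be reduced under the Lewis-acidic aluminium reagent. Fallback: a low-temperature aldol and elimination sequence replaces the vinylmetal addition. It sets out from 19 and returns at 21.
   - Addition of the lithium enolate of methyl 3-(dimethylamino)propanoate at −78 °C should give the amino diol ester F14.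
   - Methyl iodide should give the trimethylammonium iodide F15.
   - DBU-induced β-elimination of trimethylamine should then give 21.

**Further compounds**

F1 | step 19 | (3S,7S)-7-[(4R)-2,2-dimethyl-1,3-dioxolan-4-yl]-3-methyloct-1-en-3-ol | C=C[C@@](C)(O)CCC[C@H](C)[C@@H]1COC(C)(C)O1
F2 | step 19 | (2R,3S,7S)-3,7-dimethylnon-8-ene-1,2,7-triol | C=C[C@@](C)(O)CCC[C@H](C)[C@@H](O)CO
F3 | step 19 | (2R,3S,7S)-2,7-dihydroxy-3,7-dimethylnon-8-enal | C=C[C@@](C)(O)CCC[C@H](C)[C@@H](O)C=O
F4 | step 19 | tert-butyl{[(3E)-4-methylhepta-3,6-dien-1-yl]oxy}dimethylsilane | C=CC/C(C)=C/CCO[Si](C)(C)C(C)(C)C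
F5 | step 19 | (3E)-4-methylhepta-3,6-dien-1-ol | C=CC/C(C)=C/CCO
F6 | step 19 | (3E)-4-methylhepta-3,6-dienal | C=CC/C(C)=C/CC=O
F7 | step 19 | methyl (5E)-3-hydroxy-6-methyl-2-methylidenenona-5,8-dienoate | C=CC/C(C)=C/CC(O)C(=C)C(=O)OC
F8 | step 19 | methyl (2Z,5E)-2-(bromomethyl)-6-methylnona-2,5,8-trienoate | BrC/C(C(=O)OC)=C\C/C=C(C)/CC=C
F9 | step 19 | open-chain hydroxy ester, methyl (3S,4R,5R,6S,10S)-4,5,10-trihydroxy-6,10-dimethyl-2-methylidene-3-[(2E)-3-methylhexa-2,5-dien-1-yl]dodec-11-enoate | C=C(C(=O)OC)[C@H](C/C=C(C)/CC=C)[C@@H](O)[C@H](O)[C@@H](C)CCC[C@](C)(O)C=C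
F10 | step 19 | acyclic cis-lactone, (4S,5R)-5-[(1R,2S,6S)-1,6-dihydroxy-2,6-dimethyloct-7-en-1-yl]-3-methylidene-4-[(2E)-3-methylhexa-2,5-dien-1-yl]oxolan-2-one | C=C1C(=O)O[C@@H]([C@H](O)[C@@H](C)CCC[C@](C)(O)C=C)[C@H]1C/C=C(C)/CC=C
F11 | step 20 | 8,13-bis-O-(triethylsilyl) ether of 28 | C=C1C(=O)O[C@H]2[C@H](O[Si](CC)(CC)CC)[C@@H](C)CCC[C@](C)(O[Si](CC)(CC)CC)/C=C\C/C(C)=C/C[C@@H]12
F12 | step 20 | C3-bromo C4-hydroxy bromohydrin of F11 (anti) | C=C1C(=O)O[C@H]2[C@H](O[Si](CC)(CC)CC)[C@@H](C)CCC[C@](C)(O[Si](CC)(CC)CC)/C=C\C[C@@](C)(O)[C@@H](Br)C[C@@H]12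
F13 | step 20 | 8,13-bis-O-(triethylsilyl) ether of 29 | C=C1C(=O)O[C@H]2[C@H](O[Si](CC)(CC)CC)[C@@H](C)CCC[C@](C)(O[Si](CC)(CC)CC)/C=C\C[C@@]3(C)O[C@@H]3C[C@@H]12
F14 | step 15 | methyl (5E,8Z,10S,14S)-2-[(dimethylamino)methyl]-14-[(4R)-2,2-dimethyl-1,3-dioxolan-4-yl]-3,10-dihydroxy-6,10-dimethylpentadeca-5,8-dienoate | COC(=O)C(CN(C)C)C(O)C/C=C(C)/C/C=C\[C@@](C)(O)CCC[C@H](C)[C@@H]1COC(C)(C)O1
F15 | step 15 | N-methyl trimethylammonium iodide of F14 | COC(=O)C(C[N+](C)(C)C)C(O)C/C=C(C)/C/C=C\[C@@](C)(O)CCC[C@H](C)[C@@H]1COC(C)(C)O1.[I-]
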